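## Analysis of the target

The target 16 is a 1,4-benzoquinone in which five of the six ring carbons are substituted: numbering the ring C1 (carbonyl), C2 (OH), C3 (unbranched pentadecyl chain), C4 (carbonyl), C5 (OMe) and C6 (H), only C6 carries hydrogen. There is no stereocentre and no stereogenic double bond, so the whole problem is one of regiochemistry on a six-membered ring bearing four oxygen atoms. The sensitive groups are the C2 hydroxyl, a vinylogous carboxylic acid that is acidic and would quench any organometallic reagent, the C5 methoxy group, a vinylogous ester open to exchange by addition–elimination, the free C6 position, a conjugate-acceptor site, and the quinone itself, which is easily reduced. The difficulty is that O2 and O5 are chemically almost alike, yet one must finish as OH and the other as OMe, with the chain beside the hydroxyl and not beside the methoxy group. The strategy rests on the contiguous unit C1(=O)–C2(OH)–C3(pentadecyl)–C4(=O): four carbons carrying three oxygens and one alkyl group, which is the substitution pattern of a 3-alkoxy-4-alkylcyclobutene-1,2-dione made from a squarate ester. What is then missing is only C5(OMe)–C6(H), a 2-methoxyvinyl unit that brings its own methyl ether, so the two ether oxygens never have to be told apart on the finished ring.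

## Retrosynthetic reasoning

16 from 15. The O–C bond of a tert-butyl ether on O2 is cut. A free vinylogous acid would not survive the organometallic and oxidative steps, so O2 is carried through the route as the tert-butyl ether of 15. Anhydrous acid removes that group by ionisation, a pathway that is closed to the methyl ether on O5. The forward step has to cleave one ether and leave the other.

15 from 14. This is a change of oxidation level only. The ring-forming step delivers the aromatic, reduced level, so quinone 15 is traced back to hydroquinone 14. The forward step needs a neutral oxidant that spares the tert-butyl ether.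

14 from 11, through 13 and 12. The C4–C5 bond of the target is cut and the transannular C1–C4 bond is re-formed, which contracts the benzene ring to cyclobutenone 11. This is the natural seam of the molecule: C1 to C4 with all three oxygens and the chain come from the four-membered ring, and C5–C6 is a two-carbon side arm. The forward reaction is a thermal, reagent-free ring expansion in which strain release and aromatisation pay for the new bond. It has to open the small ring with the vinyl group turned toward the ketene of 12, so that 12 can close to 13.

11 from 6 and 10. The bond between the carbinol carbon and the vinyl group, C1–C6 of the target, is cut. In the forward sense vinyllithium 10 must choose between the two carbonyl groups of 6. They differ electronically: the one next to the chain-bearing carbon is the carbonyl of a vinylogous ester, and the one next to the tert-butoxy-bearing carbon is a plain ketone. Addition to the ketone places the vinyl group exactly where the ring expansion needs it.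

10 from 9, and 9 from 7 through 8. The carbon–lithium bond of 10 is traced to the carbon–bromine bond of 9 by halogen–metal exchange with retention of geometry. The Z geometry is wanted for the persistence of 10, not for the ring expansion. Bromide 9 comes from enol ether 7 by addition of the halogen across the double bond, which gives 8, and base-induced loss of hydrogen halide from 8.

6 from 4 through 5, and 4 from 2 and 3, with 3 from 1. The ring-to-chain bond at C3 of the target is cut. The two carbonyl groups of squarate ester 2 are equivalent, so the first addition of organomagnesium reagent 3, made from 1, raises no regiochemical question. Adduct 4 is then transposed through 5, with loss of one tert-butoxy group, to 6. This step desymmetrises the ring and creates the two unlike carbonyl groups on which the next disconnection depends.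

## Alternatives that were turned down

Alternative 1: The ring is cut at C3–C4 and C5–C6. The carbons C6, C1, C2 and C3 with the chain then come from nonadecane-2,3-dione A1, and C4 and C5 come from diethyl oxalate A2.
- Forward key step: under an alkoxide base the methyl group and the methylene group that flank the diketone of A1 each attack one ester carbon of A2 in a double Claisen condensation. This closes the ring as 2,5-dihydroxy-3-pentadecylcyclohexa-2,5-diene-1,4-dione A3.
- For it: A2 is a cheap bulk ester, all four oxygens arrive at the quinone oxidation level in one operation, and a single O-methylation of A3 would finish the synthesis. On step count it is clearly stronger than the chosen route.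
- Against it: A1 is not a stock compound and needs a regioselective α-oxidation of a long-chain methyl ketone. An enolisable 1,2-dione such as A1 also condenses with itself under alkoxide, in competition with its acylation by A2. Most seriously, in A3 the two hydroxyls exchange roles with the carbonyl oxygens by tautomerism, so the final methylation must distinguish the oxygen next to C6–H from the one next to the chain by sterics alone. A wrong methylation gives a constitutional isomer of 16 that would be hard to separate.
- Comparison: the chosen route spends more steps but never holds two equivalent oxygens. The ether on O2 and the ether on O5 enter in different steps and from different reagents.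

Alternative 2: Three ring bonds are cut, C3–C4, C1–C2 and C4–C5. This gives a four-carbon vinylketene, to be generated from (E)-1-diazo-4-methoxybut-3-en-2-one A4, and the two-carbon siloxyalkyne (heptadec-1-yn-1-yloxy)triisopropylsilane A5.
- Forward key step: light converts A4 by Wolff rearrangement into a methoxy-substituted vinylketene. This adds to A5 in a [2+2] fashion, and the resulting vinylcyclobutenone opens and recloses (four-electron opening, six-electron closure) to 6-methoxy-2-pentadecyl-3-(triisopropylsilyloxy)phenol A6.
- For it: it is as convergent as the chosen route. The regiochemistry of A6 follows from the polarity of the ketene and of the ynol ether A5, and the sequence ends in the same kind of pericyclic cascade, so on mechanistic reliability the two are equal.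
- Against it: A6 carries only three of the four ring oxygens, so C1 of the target is still C–H; a para-oxidation of the phenol and a desilylation must follow. A4 and A5 each need their own multistep preparation and are delicate: A4 is a diazo ketone that is also a vinylogous ester, and A5 is a hydrolytically labile ynol silyl ether. The ketene from A4 carries hydrogen at its α-carbon and can dimerise during photolysis.
- Comparison: the chosen route isolates its cyclobutenone 11 as an ordinary intermediate, built from a four-membered ring that already holds three oxygens. It needs no diazo compound, no photochemistry and no late C–H oxidation.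

Alternative 3: A single ring bond, C2–C3, is cut, which opens the ring to methyl 3,5,7-trioxodocosanoate A7.
- Forward key step: mild aqueous base induces an intramolecular aldol attack of C2 of the chain of A7 on its C7 ketone. Dehydration and enolisation give methyl 2,4-dihydroxy-6-pentadecylbenzoate A8.
- For it: the cyclisation of A7 is biomimetic and operationally the mildest of all four ring-forming steps, with no cryogenic organometallics. On that point it is stronger than the chosen route.
- Against it: A8 has the wrong substitution for 16. It has ring oxygens only at C1 and C5 of the target, an ester carbon at C2 where a hydroxyl is needed, and hydrogen at C4 where a carbonyl is needed. After the key step one phenol must be methylated selectively, the ester carbon exchanged for oxygen, and the electron-rich ring oxidised at C4. That is at least four further steps, one of them an arene oxidation with its own regiochemical question. A7 itself requires polyanion acylation chemistry.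
- Comparison: the chosen route delivers all four oxygens and the chain on the correct atoms directly from its building blocks. Only the oxidation of 14 and one deprotection follow its key step.

Key step: step 5

Remark: 2 and 7 are taken as purchasable (7 is a gas at room temperature and is condensed at −78 °C). The two-carbon unit is taken from an enol ether and not from a 2-haloacetaldehyde acetal, because a lithiated acetal of that kind would lose alkoxide by β-elimination at once.

## Route

Step 1
Reactants: 1 1-bromopentadecane; 2 di-tert-butyl squarate (3,4-di-tert-butoxycyclobut-3-ene-1,2-dione)
Product: 4 rac-2,3-di-tert-butoxy-4-hydroxy-4-pentadecylcyclobut-2-en-1-one, via pentadecylmagnesium bromide 3 (not isolated)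
Conditions: 1, Mg, THF, 40 °C; then add to 2, THF, −78 °C; sat. aq. NH4Cl
Reagents that add atoms: none
Why: Grignard formation followed by 1,2-addition to one of the two equivalent carbonyl groups of the squarate ester; after the first addition the remaining carbonyl is that of a vinylogous ester on a ring that already carries an alkoxide, so a second addition is not expected at −78 °C. The new carbinol carbon is a stereocentre, formed racemic and removed again in step 2.

Step 2
Reactants: 4 rac-2,3-di-tert-butoxy-4-hydroxy-4-pentadecylcyclobut-2-en-1-one
Product: 6 3-tert-butoxy-4-pentadecylcyclobut-3-ene-1,2-dione, via trifluoroacetate ester 5 (not isolated)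
Conditions: (CF3CO)2O, THF, −78 °C; then cold aq. NaHCO3
Reagents that add atoms: water, O
Why: Squarate-adduct rearrangement (1,3-carbonyl transposition): trifluoroacetylation of the tertiary alcohol gives 5, which ionises to a cyclobutenyl cation held as an oxocarbenium ion by the tert-butoxy group on C2; water adds there on quenching and the hemiketal expels tert-butanol. The tert-butoxy group on C3 sits at the centre of the allyl cation, is not attacked and becomes the vinylogous ester of 6; the low temperature and the bicarbonate quench should keep the trifluoroacetic acid formed from cleaving it.

Step 3
Reactants: 7 methyl vinyl ether (methoxyethene)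
Product: 9 (Z)-1-bromo-2-methoxyethene, via 1,2-dibromo-1-methoxyethane 8 (not isolated)
Conditions: Br2, pentane, −78 °C; concentrate; PhNEt2, 95 °C, distil out; fractionate; store over K2CO3
Reagents that add atoms: bromine, BrBr
Why: Electrophilic addition of bromine to the enol ether gives the α,β-dibromo ether 8, and the tertiary aniline removes HBr through the readily ionised α-bromo ether (E1-like dehydrobromination), the classical route to 2-bromovinyl ethers. The cis (Z) isomer is the one expected to predominate, as in the ethyl series, and fractional distillation should enrich it further.

Step 4
Reactants: 9 (Z)-1-bromo-2-methoxyethene; 6 3-tert-butoxy-4-pentadecylcyclobut-3-ene-1,2-dione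
Product: 11 rac-3-tert-butoxy-4-hydroxy-4-[(Z)-2-methoxyethenyl]-2-pentadecylcyclobut-2-en-1-one, via (Z)-2-methoxyethenyllithium 10 (not isolated)
Conditions: 9, t-BuLi (2 equiv), Et2O, −78 °C; cannulate into 6, THF, −78 °C; H2O quench at −78 °C; Et3N-deactivated SiO2 or use crude
Reagents that add atoms: none
Why: Bromine–lithium exchange on a vinyl bromide proceeds with retention, and the Z lithium reagent 10 is held by internal O–Li coordination, so it should persist at −78 °C; it then adds 1,2 to the C2 carbonyl of 6, the one next to the tert-butoxy-bearing carbon, because the C1 carbonyl is deactivated as the carbonyl of a vinylogous ester (O=C1–C4=C3–O-t-Bu). The new carbinol stereocentre is racemic and is destroyed in step 5; the neutral quench and the base-treated silica are chosen to avoid ionisation of the enol-ether-substituted tertiary carbinol.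

Step 5
Reactants: 11 rac-3-tert-butoxy-4-hydroxy-4-[(Z)-2-methoxyethenyl]-2-pentadecylcyclobut-2-en-1-one
Product: 14 2-tert-butoxy-5-methoxy-3-pentadecylbenzene-1,4-diol, via dienylketene 12 (not isolated), via cyclohexadienone 13 (not isolated)
Conditions: toluene (degassed), 110 °C, Ar
Reagents that add atoms: none
Why: Heating breaks the C1–C4 bond of the cyclobutenone (its own numbering) in a thermal conrotatory four-electron electrocyclic opening and gives dienylketene 12. The hydroxyl on C4, a lone-pair donor, rotates outward as donors do in cyclobutene openings, so the methoxyvinyl group turns inward and ends cis to the ketene across the new double bond. The ketene carbon (C4 of the target) then bonds to the methoxy-bearing vinyl carbon (C5 of the target) in a six-electron disrotatory electrocyclisation, the mode by which the one new ring, the six-membered carbocycle, is closed as cyclohexa-2,4-dienone 13. Enolisation of 13 gives the aromatic diol 14 and removes the only stereocentre that appears on the way, so no lasting stereocentre is set and none needs control. The closest known reaction type is the thermal ring expansion of 4-alkenyl-4-hydroxycyclobutenones to hydroquinones (Moore rearrangement). The only selectivity required is the torquoselectivity of the opening, which the C4 hydroxyl secures; regiochemistry cannot go astray because every ring atom already carries its final substituent after steps 2 and 4, and either geometry of the enol ether would converge on the same arene. Release of ring strain and aromatisation make the sequence irreversible overall, and it needs no reagent, which suits the acid-sensitive enol ether and tert-butyl ether.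

Step 6
Reactants: 14 2-tert-butoxy-5-methoxy-3-pentadecylbenzene-1,4-diol
Product: 15 2-tert-butoxy-5-methoxy-3-pentadecylcyclohexa-2,5-diene-1,4-dione
Conditions: Ag2O, Et2O, rt
Reagents that add atoms: none
Why: Oxidation of a hydroquinone to a 1,4-benzoquinone; the electron-rich trioxygenated diol gives up two electrons and two protons to Ag2O under neutral conditions, which leave the acid-labile tert-butyl ether and the methyl ether untouched.

Step 7
Reactants: 15 2-tert-butoxy-5-methoxy-3-pentadecylcyclohexa-2,5-diene-1,4-dione
Product: 16 2-hydroxy-5-methoxy-3-pentadecylcyclohexa-2,5-diene-1,4-dione (target)
Conditions: CF3CO2H, CH2Cl2, 0 °C to rt; evaporate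
Reagents that add atoms: none
Why: Acidolysis of a tert-butyl ether: protonation of the vinylogous ester and E1 loss of the tert-butyl group as 2-methylpropene frees the C2 hydroxyl, whereas the C5 methyl ether cannot ionise and, with no nucleophile present, cannot be exchanged. Here the two oxygens, told apart since step 2, end as OH and OMe.

## Compound list

1 | 1-bromopentadecane | CCCCCCCCCCCCCCCBr | starting material
2 | di-tert-butyl squarate (3,4-di-tert-butoxycyclobut-3-ene-1,2-dione) | CC(C)(C)OC1=C(OC(C)(C)C)C(=O)C1=O | starting material
3 | pentadecylmagnesium bromide | CCCCCCCCCCCCCCC[Mg]Br | intermediate (not isolated)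
4 | rac-2,3-di-tert-butoxy-4-hydroxy-4-pentadecylcyclobut-2-en-1-one | CCCCCCCCCCCCCCCC1(O)C(OC(C)(C)C)=C(OC(C)(C)C)C1=O | intermediate
5 | rac-2,3-di-tert-butoxy-4-oxo-1-pentadecylcyclobut-2-en-1-yl 2,2,2-trifluoroacetate | CCCCCCCCCCCCCCCC1(OC(=O)C(F)(F)F)C(OC(C)(C)C)=C(OC(C)(C)C)C1=O | intermediate (not isolated)
6 | 3-tert-butoxy-4-pentadecylcyclobut-3-ene-1,2-dione | CCCCCCCCCCCCCCCC1=C(OC(C)(C)C)C(=O)C1=O | intermediate
7 | methyl vinyl ether (methoxyethene) | COC=C | starting material
8 | rac-1,2-dibromo-1-methoxyethane | COC(Br)CBr | intermediate (not isolated)
9 | (Z)-1-bromo-2-methoxyethene | CO/C=C\Br | intermediate
10 | (Z)-2-methoxyethenyllithium | CO/C=C\[Li] | intermediate (not isolated)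
11 | rac-3-tert-butoxy-4-hydroxy-4-[(Z)-2-methoxyethenyl]-2-pentadecylcyclobut-2-en-1-one | CCCCCCCCCCCCCCCC1=C(OC(C)(C)C)C(O)(/C=C\OC)C1=O | intermediate
12 | (3Z,5Z)-3-tert-butoxy-4-hydroxy-6-methoxy-2-pentadecylhexa-1,3,5-trien-1-one | CCCCCCCCCCCCCCCC(=C=O)/C(OC(C)(C)C)=C(O)\C=C/OC | intermediate (not isolated)
13 | rac-3-tert-butoxy-4-hydroxy-6-methoxy-2-pentadecylcyclohexa-2,4-dien-1-one | CCCCCCCCCCCCCCCC1=C(OC(C)(C)C)C(O)=CC(OC)C1=O | intermediate (not isolated)
14 | 2-tert-butoxy-5-methoxy-3-pentadecylbenzene-1,4-diol | CCCCCCCCCCCCCCCc1c(OC(C)(C)C)c(O)cc(OC)c1O | intermediate
15 | 2-tert-butoxy-5-methoxy-3-pentadecylcyclohexa-2,5-diene-1,4-dione | CCCCCCCCCCCCCCCC1=C(OC(C)(C)C)C(=O)C=C(OC)C1=O | intermediate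
16 | 2-hydroxy-5-methoxy-3-pentadecylcyclohexa-2,5-diene-1,4-dione | CCCCCCCCCCCCCCCC1=C(O)C(=O)C=C(OC)C1=O | target

## Step count and least certain steps

Total step count: 7. Longest linear sequence: 6 steps (steps 1, 2, 4, 5, 6 and 7). Step 3 is a one-step side branch that joins at step 4.

Step 5, the key step. What may go wrong: part of the material may open with the opposite sense of rotation, hydroxyl inward, after which the hydroxyl adds to the ketene and the material drains into a five-membered lactone. The six-electron closure may also be slowed because the Z-methoxy group points into the forming ring, which leaves time for ketene dimerisation or for loss of methanol from the enol ether under traces of acid at 110 °C. The torquoselectivity rests on a single donor substituent, and a free hydroxyl is both the trap for the ketene and the handle for ionisation. Fallback, setting out from 6 and rejoining the route at 14: 10 is generated and added to 6 as in step 4, but the lithium alkoxide is not protonated; it is silylated in the same flask with Me3SiCl. This gives rac-3-tert-butoxy-4-[(Z)-2-methoxyethenyl]-2-pentadecyl-4-(trimethylsilyloxy)cyclobut-2-en-1-one F1, which has no hydroxyl to capture a ketene or to ionise and should tolerate chromatography. Heated in toluene, F1 should open with the silyloxy group rotating outward, close in the same six-electron mode and enolise to 3-tert-butoxy-6-methoxy-2-pentadecyl-4-(trimethylsilyloxy)phenol F2. Brief methanolysis of F2 (K2CO3 cat., MeOH, Ar, 0 °C) returns 14.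

Step 4. What may go wrong: 10 may fragment by loss of lithium methoxide if the solution warms, and any E bromide carried in 9 would fragment faster still, so that an acetylide instead of the vinyl reagent is fed into the addition. The tertiary carbinol of 11 may also ionise during work-up or chromatography, since a 2-alkoxyvinyl carbinol is a latent enal. Fallback, setting out from 9 and 6 and rejoining the route at 11: treatment of 9 with LiN(i-Pr)2 (2 equiv, THF, −78 to 0 °C) should remove HBr and metallate the resulting alkyne to lithium methoxyacetylide F3, an alkynyllithium that cannot undergo β-elimination. Addition of F3 to the C2 carbonyl of 6 at −78 °C and a water quench would give rac-3-tert-butoxy-4-hydroxy-4-(methoxyethynyl)-2-pentadecylcyclobut-2-en-1-one F4. Cis semi-hydrogenation of the alkoxyalkyne of F4 (H2, Pd on CaCO3 poisoned with Pb(OAc)2, quinoline, EtOAc, rt) should deliver the Z enol ether 11, which is taken crude into step 5; the tetrasubstituted ring alkene is not expected to be reduced.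

Step 2. What may go wrong: the second tert-butyl group may be lost by acidolysis under the trifluoroacetic acid set free, since the vinylogous tert-butyl ester of 6 is by design acid-labile; ionisation of 5 may also be incomplete at −78 °C. Fallback, setting out from 4 and rejoining the route at 6: aqueous HCl in THF performs the same transposition and deliberately strips both tert-butyl groups, giving 3-hydroxy-4-pentadecylcyclobut-3-ene-1,2-dione F5. Ag2O converts F5 into silver 3,4-dioxo-2-pentadecylcyclobut-1-en-1-olate F6, which is O-alkylated with 2-chloro-2-methylpropane in Et2O. Alkylation at either of the two conjugated oxygens of the anion gives the same compound, 6.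

## Further compounds

F1 | step 5 | rac-3-tert-butoxy-4-[(Z)-2-methoxyethenyl]-2-pentadecyl-4-(trimethylsilyloxy)cyclobut-2-en-1-one | CCCCCCCCCCCCCCCC1=C(OC(C)(C)C)C(O[Si](C)(C)C)(/C=C\OC)C1=O
F2 | step 5 | 3-tert-butoxy-6-methoxy-2-pentadecyl-4-(trimethylsilyloxy)phenol | CCCCCCCCCCCCCCCc1c(OC(C)(C)C)c(O[Si](C)(C)C)cc(OC)c1O
F3 | step 4 | lithium methoxyacetylide | COC#C[Li]
F4 | step 4 | rac-3-tert-butoxy-4-hydroxy-4-(methoxyethynyl)-2-pentadecylcyclobut-2-en-1-one | CCCCCCCCCCCCCCCC1=C(OC(C)(C)C)C(O)(C#COC)C1=O
F5 | step 2 | 3-hydroxy-4-pentadecylcyclobut-3-ene-1,2-dione | CCCCCCCCCCCCCCCC1=C(O)C(=O)C1=O
F6 | step 2 | silver 3,4-dioxo-2-pentadecylcyclobut-1-en-1-olate | CCCCCCCCCCCCCCCC1=C([O-])C(=O)C1=O.[Ag+]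
A1 | alternative 1 | nonadecane-2,3-dione | CC(=O)C(=O)CCCCCCCCCCCCCCCC
A2 | alternative 1 | diethyl oxalate | CCOC(=O)C(=O)OCC
A3 | alternative 1 | 2,5-dihydroxy-3-pentadecylcyclohexa-2,5-diene-1,4-dione | CCCCCCCCCCCCCCCC1=C(O)C(=O)C=C(O)C1=O
A4 | alternative 2 | (E)-1-diazo-4-methoxybut-3-en-2-one | CO/C=C/C(=O)C=[N+]=[N-]
A5 | alternative 2 | (heptadec-1-yn-1-yloxy)triisopropylsilane | CCCCCCCCCCCCCCCC#CO[Si](C(C)C)(C(C)C)C(C)C
A6 | alternative 2 | 6-methoxy-2-pentadecyl-3-(triisopropylsilyloxy)phenol | CCCCCCCCCCCCCCCc1c(O[Si](C(C)C)(C(C)C)C(C)C)ccc(OC)c1O
A7 | alternative 3 | methyl 3,5,7-trioxodocosanoate | CCCCCCCCCCCCCCCC(=O)CC(=O)CC(=O)CC(=O)OC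
A8 | alternative 3 | methyl 2,4-dihydroxy-6-pentadecylbenzoate | CCCCCCCCCCCCCCCc1cc(O)cc(O)c1C(=O)OC
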